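**Retrosynthetic overview**
1. Target ⇒ its catechol diacetate. The acetates come off last under base, so the free 4-OH never meets acid next to the Δ7 alkene.
2. Bicyclic diacetate ⇒ open-chain (2E,6E)-farnesylarene. Rings A and B close together in one chiral-proton-initiated cation–olefin bicyclisation on the complete carbon skeleton; C5, C9, C10 and the Δ7 alkene all arise here.
3. Farnesylarene ⇒ aryl bromide + (2E,6E)-farnesylstannane (Stille coupling, neutral, acetate-tolerant).
4. Aryl bromide ⇒ methyl 3-bromo-4,5-dihydroxybenzoate + Ac2O; stannane ⇒ (2E,6E)-farnesyl bromide + Bu3SnLi.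
5. Ring order: the benzene ring is bought; rings A and B of the decalin form simultaneously in the fourth step.

Assumption: the (R)-configured 3,3'-dichloro-BINOL·SbCl5 acid gives the (5S,10S) decalin, as BINOL-derived acids of this kind do with related (E,E)-polyprenyl substrates; if the first run shows the opposite sense, the (S)-ligand is used with nothing else changed.

**Step 1**
Reactants: 1 methyl 3-bromo-4,5-dihydroxybenzoate
Product: 2 methyl 3,4-diacetoxy-5-bromobenzoate
Conditions: Ac2O (2.5 equiv), pyridine (3 equiv), DMAP (5 mol %), CH2Cl2, 0 °C → rt, 2 h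
Reagents that add atoms: acetic anhydride, CC(=O)OC(C)=O
Why: DMAP-catalysed O-acylation of both phenols is fast and clean, and the two electron-withdrawing acetates later keep O-4 and the aromatic ring from acting as nucleophiles in the cationic step; no stereocentre is formed.

**Step 2**
Reactants: 3 (2E,6E)-farnesyl bromide [(2E,6E)-1-bromo-3,7,11-trimethyldodeca-2,6,10-triene]
Product: 4 tributyl[(2E,6E)-3,7,11-trimethyldodeca-2,6,10-trien-1-yl]stannane
Conditions: Bu3SnH, LiN(i-Pr)2 (commercial solution), THF, 0 °C, 20 min (gives Bu3SnLi); then 3, −78 → −30 °C, 1 h; Et3N-deactivated silica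
Reagents that add atoms: tributyltin hydride, CCCC[SnH](CCCC)CCCC
Why: SN2 displacement of the primary allylic bromide by the soft stannyl anion (nucleophilic stannylation) at low temperature gives the α-substituted allylstannane with both E alkenes untouched; no stereocentre is formed.

**Step 3**
Reactants: 2 methyl 3,4-diacetoxy-5-bromobenzoate; 4 tributyl[(2E,6E)-3,7,11-trimethyldodeca-2,6,10-trien-1-yl]stannane (1.3 equiv)
Product: 5 methyl 3,4-diacetoxy-5-[(2E,6E)-3,7,11-trimethyldodeca-2,6,10-trien-1-yl]benzoate
Conditions: Pd(PPh3)4 (5 mol %), degassed DMF, 90 °C, 12 h; MeCN/hexane partition to remove tin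
Reagents that add atoms: none
Why: Stille cross-coupling, in which oxidative addition of the electron-poor aryl bromide to zerovalent palladium, allyl transfer from tin and reductive elimination at the less hindered allyl terminus give the linear (2E,6E)-farnesylarene under neutral conditions that leave the aryl acetates and the methyl ester alone; no stereocentre is formed.

**Step 4**
Reactants: 5 methyl 3,4-diacetoxy-5-[(2E,6E)-3,7,11-trimethyldodeca-2,6,10-trien-1-yl]benzoate
Product: 6 methyl 3,4-diacetoxy-5-{[(1S,4aS,8aS)-2,5,5,8a-tetramethyl-1,4,4a,5,6,7,8,8a-octahydronaphthalen-1-yl]methyl}benzoate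
Conditions: SbCl5·(R)-3,3'-dichloro-1,1'-bi-2-naphthol (1:1 complex, 1.5 equiv), CH2Cl2, −78 °C, 8–12 h; Et3N quench at −78 °C; AgNO3–silica chromatography, then recrystallisation to >99% ee
Reagents that add atoms: none
Why: Proposed new method: the chiral Brønsted acid formed from SbCl5 and the (R)-binaphthol protonates the terminal isopropylidene alkene of the chair–chair folded (2E,6E)-triene on one enantiotopic face, the two anti additions across the E alkenes close rings A and B together as the trans-decalin with 5α-H, 10β-CH3 and equatorial 9β-CH2Ar (5S,9S,10S), and because the diacetoxybenzoate ring and its acylated O-4 are too electron-poor to trap the C8 cation (which would give the indane- or chromane-fused tetracycles) the cation loses the axial H-7 to give the trisubstituted Δ7 alkene, any exocyclic isomer being re-protonated and funnelled into the ring; the closest known reaction type is the enantioselective proton-initiated polyene cyclisation with BINOL-derived Lewis-acid-assisted Brønsted acids, known mainly with arene or hydroxyl terminators and here extended to termination by elimination.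

**Step 5**
Reactants: 6 methyl 3,4-diacetoxy-5-{[(1S,4aS,8aS)-2,5,5,8a-tetramethyl-1,4,4a,5,6,7,8,8a-octahydronaphthalen-1-yl]methyl}benzoate
Product: 7 methyl 3,4-dihydroxy-5-{[(1S,4aS,8aS)-2,5,5,8a-tetramethyl-1,4,4a,5,6,7,8,8a-octahydronaphthalen-1-yl]methyl}benzoate (target)
Conditions: K2CO3 (0.2 equiv), degassed MeOH, Ar, 0 °C → rt, 1 h; aq. NH4Cl
Reagents that add atoms: none
Why: Base-catalysed transesterification (methanolysis) removes the aryl acetates much faster than anything else reacts, the methyl ester being degenerate in methanol, and the non-acidic medium avoids proton-induced closure of the free 4-OH onto the Δ7 alkene; no stereocentre is touched.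

**Compound list**
1 | methyl 3-bromo-4,5-dihydroxybenzoate | COC(=O)c1cc(O)c(O)c(Br)c1 | starting material
2 | methyl 3,4-diacetoxy-5-bromobenzoate | COC(=O)c1cc(OC(C)=O)c(OC(C)=O)c(Br)c1 | intermediate
3 | (2E,6E)-farnesyl bromide | BrC/C=C(\C)CC/C=C(\C)CCC=C(C)C | starting material
4 | tributyl[(2E,6E)-3,7,11-trimethyldodeca-2,6,10-trien-1-yl]stannane | CCCC[Sn](CCCC)(CCCC)C/C=C(\C)CC/C=C(\C)CCC=C(C)C | intermediate
5 | methyl 3,4-diacetoxy-5-[(2E,6E)-3,7,11-trimethyldodeca-2,6,10-trien-1-yl]benzoate | COC(=O)c1cc(OC(C)=O)c(OC(C)=O)c(C/C=C(\C)CC/C=C(\C)CCC=C(C)C)c1 | intermediate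
6 | methyl 3,4-diacetoxy-5-{[(1S,4aS,8aS)-2,5,5,8a-tetramethyl-1,4,4a,5,6,7,8,8a-octahydronaphthalen-1-yl]methyl}benzoate | COC(=O)c1cc(OC(C)=O)c(OC(C)=O)c(C[C@H]2C(C)=CC[C@H]3C(C)(C)CCC[C@]23C)c1 | intermediate
7 | methyl 3,4-dihydroxy-5-{[(1S,4aS,8aS)-2,5,5,8a-tetramethyl-1,4,4a,5,6,7,8,8a-octahydronaphthalen-1-yl]methyl}benzoate | COC(=O)c1cc(O)c(O)c(C[C@H]2C(C)=CC[C@H]3C(C)(C)CCC[C@]23C)c1 | target

**Step count**
Total: 5 steps. Longest linear sequence: 4 steps (1 → 2 → 5 → 6 → 7); step 2 is a one-step side branch.

**Steps most likely to fail, with fallbacks**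

Step 4 (bicyclisation) is the riskiest. The chiral acid may stop after ring A, give alkene-isomer mixtures, or give moderate ee on a substrate that ends by elimination. The fallback sets out from 5 and returns at 6 by making the two rings one after the other, so that only ring A depends on the chiral acid. Compound 5 is treated with SnCl4·(R)-2-(2-fluorobenzyloxy)-2'-hydroxy-1,1'-binaphthyl in toluene at −78 °C, which closes ring A enantioselectively and stops. This gives methyl 3,4-diacetoxy-5-{(2E)-3-methyl-5-[(1S)-2,6,6-trimethylcyclohex-2-en-1-yl]pent-2-en-1-yl}benzoate F1 together with its exocyclic isomer methyl 3,4-diacetoxy-5-{(2E)-5-[(1S)-2,2-dimethyl-6-methylidenecyclohexyl]-3-methylpent-2-en-1-yl}benzoate F2. The unseparated mixture is then treated with ClSO3H in 2-nitropropane at −78 °C. Both isomers are re-protonated to the same ring-A tertiary cation, and ring B closes through a chair transition state under control of the existing stereocentre, giving the trans-decalin and the Δ7 alkene of 6.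

Step 3 (Stille coupling) is second. Coupling at the γ-carbon (branched isomer), E/Z erosion at the 2,3-alkene or protodestannylation could lower the yield of linear 5. The fallback sets out from 2 and returns at 5 with the polarity reversed. Borylation of 2 (bis(pinacolato)diboron, PdCl2(dppf), KOAc, dioxane, 85 °C) gives methyl 3,4-diacetoxy-5-(4,4,5,5-tetramethyl-1,3,2-dioxaborolan-2-yl)benzoate F3. Allyl–aryl Suzuki–Miyaura coupling of F3 with farnesyl bromide 3 (Pd(PPh3)4, anhydrous KF, THF, 60 °C) then gives 5, with the aryl group delivered to the unhindered primary allyl terminus.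

Step 2 (stannane preparation) is third. Wurtz-type homocoupling, some SN2' product and loss of the acid-labile allylstannane on silica are the concerns. The fallback sets out from 3 and returns at 5 without any tin. Displacement of bromide in 3 with KOAc in DMF at rt gives (2E,6E)-farnesyl acetate F4. Nickel-catalysed reductive cross-electrophile coupling of F4 with aryl bromide 2 (NiCl2(dme), 4,4'-di-tert-butyl-2,2'-bipyridine, Zn dust, THF/DMA, rt to 40 °C) then gives the linear (E)-allylarene 5 directly.

**Further compounds**
F1 | step 4 | methyl 3,4-diacetoxy-5-{(2E)-3-methyl-5-[(1S)-2,6,6-trimethylcyclohex-2-en-1-yl]pent-2-en-1-yl}benzoate | COC(=O)c1cc(OC(C)=O)c(OC(C)=O)c(C/C=C(\C)CC[C@@H]2C(C)=CCCC2(C)C)c1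
F2 | step 4 | methyl 3,4-diacetoxy-5-{(2E)-5-[(1S)-2,2-dimethyl-6-methylidenecyclohexyl]-3-methylpent-2-en-1-yl}benzoate | COC(=O)c1cc(OC(C)=O)c(OC(C)=O)c(C/C=C(\C)CC[C@@H]2C(=C)CCCC2(C)C)c1
F3 | step 3 | methyl 3,4-diacetoxy-5-(4,4,5,5-tetramethyl-1,3,2-dioxaborolan-2-yl)benzoate | COC(=O)c1cc(OC(C)=O)c(OC(C)=O)c(B2OC(C)(C)C(C)(C)O2)c1
F4 | step 2 | (2E,6E)-farnesyl acetate | CC(=O)OC/C=C(\C)CC/C=C(\C)CCC=C(C)C
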